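Assumption: the target SMILES has no stereodescriptor, and the molecule has no stereocentre and no configurationally stable axis. It is therefore achiral and needs no enantiocontrol.

## Retrosynthetic overview
1. Target ⇒ (O-demethylation, quinone reduction) 2,5-dibromo-3,6-bis(2,3,5-tribromo-4-methoxyphenoxy)-1,4-benzoquinone.
2. Both diaryl ether bonds ⇒ twofold oxa-Michael addition–elimination of 2,3,5-tribromo-4-methoxyphenol on bromanil (2,5-selective).
3. Bromanil ⇒ tetrabromohydroquinone ⇒ cyclohexane-1,4-dione (bromination and aromatisation).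
4. Cyclohexane-1,4-dione ⇒ diethyl succinylsuccinate ⇒ 2 × diethyl succinate, by intermolecular Claisen condensation (key C–C bond) followed by Dieckmann closure.
5. Ring order: the central carbocycle is the only ring built (step 1) and is aromatised in step 3. The two outer rings come ready-made from 4-hydroxyphenyl benzoate (Br2, MeI, saponification, Br2).

## Route

Step 1
Reactants: 1 diethyl succinate (2 equiv)
Product: 3 diethyl 2,5-dioxocyclohexane-1,4-dicarboxylate (diethyl succinylsuccinate), via acyclic keto triester 2 (not isolated)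
Conditions: NaOEt (2 equiv per 1), EtOH, reflux, 24 h; then 2 N H2SO4
Reagents that add atoms: none
Why: An intermolecular Claisen condensation of two succinate esters forges the first ring C–C bond (2), a Dieckmann cyclisation closes the six-membered ring, and irreversible deprotonation of the bis(β-keto ester) drives both equilibria; the two α-stereocentres are enolisable and are removed later.

Step 2
Reactants: 3 diethyl 2,5-dioxocyclohexane-1,4-dicarboxylate
Product: 5 cyclohexane-1,4-dione, via bis(beta-keto acid) 4 (not isolated)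
Conditions: H2O, sealed vessel, 185–195 °C, 15 min; distillation
Reagents that add atoms: none
Why: Ester hydrolysis followed by β-keto acid decarboxylation through the cyclic six-membered transition state leaves only the symmetrical diketone.

Step 3
Reactants: 5 cyclohexane-1,4-dione
Product: 8 2,3,5,6-tetrabromobenzene-1,4-diol (tetrabromohydroquinone), via 2-bromocyclohexane-1,4-dione 6 (not isolated), via hydroquinone 7 (not isolated)
Conditions: Br2 (5.5 equiv), AcOH, 20 → 90 °C; cool, dilute with H2O, filter
Reagents that add atoms: bromine, BrBr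
Why: Acid-catalysed α-bromination, HBr elimination and keto–enol tautomerisation aromatise the dione, and exhaustive electrophilic aromatic bromination then funnels every partly brominated species to the one perbrominated, poorly soluble product.

Step 4
Reactants: 8 tetrabromohydroquinone
Product: 9 2,3,5,6-tetrabromo-1,4-benzoquinone (bromanil)
Conditions: conc. HNO3, AcOH, 60 °C; filter the yellow plates
Reagents that add atoms: none
Why: This is a hydroquinone-to-quinone oxidation, and with no free ring position nitration cannot compete, so any quinone already present in crude 8 converges to the same product.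

Step 5
Reactants: 10 4-hydroxyphenyl benzoate
Product: 11 3,5-dibromo-4-hydroxyphenyl benzoate
Conditions: Br2 (2.1 equiv), AcOH, rt
Reagents that add atoms: bromine, BrBr
Why: In this electrophilic aromatic bromination the free OH (para position blocked) directs to both of its ortho positions, while the acylated oxygen is too weak a donor to compete.

Step 6
Reactants: 11 3,5-dibromo-4-hydroxyphenyl benzoate
Product: 12 3,5-dibromo-4-methoxyphenyl benzoate
Conditions: MeI (1.5 equiv), K2CO3, acetone, 45 °C
Reagents that add atoms: iodomethane, CI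
Why: In this Williamson ether synthesis the acidic 2,6-dibromophenol is fully deprotonated by carbonate and undergoes SN2 with unhindered MeI faster than it can attack the robust benzoate.

Step 7
Reactants: 12 3,5-dibromo-4-methoxyphenyl benzoate
Product: 13 3,5-dibromo-4-methoxyphenol
Conditions: LiOH (3 equiv), THF/H2O, rt; then 1 M HCl; NaHCO3 wash
Reagents that add atoms: none
Why: Saponification of an aryl ester (acyl–oxygen cleavage) frees the phenol that lies para to the methoxy group and leaves the aryl bromides and methyl ether untouched.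

Step 8
Reactants: 13 3,5-dibromo-4-methoxyphenol
Product: 14 2,3,5-tribromo-4-methoxyphenol
Conditions: Br2 (1.00 equiv, slow addition), CH2Cl2/AcOH, 0 °C
Reagents that add atoms: bromine, BrBr
Why: This electrophilic aromatic bromination occurs ortho to OH, where the two open sites are equivalent so only one monobromide can form, and the new bromine (meta to the last free site) strongly retards a second bromination.

Step 9
Reactants: 9 bromanil (1 equiv); 14 2,3,5-tribromo-4-methoxyphenol (2.1 equiv)
Product: 17 2,5-dibromo-3,6-bis(2,3,5-tribromo-4-methoxyphenoxy)-1,4-benzoquinone, via sodium aryloxide 15 (not isolated), via monoaryloxy tribromoquinone 16 (not isolated)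
Conditions: 14, NaH (2.05 equiv), THF, 0 °C; then add to 9, THF, 0 → 45 °C
Reagents that add atoms: none
Why: In this twofold oxa-Michael addition–elimination on the tetrahaloquinone, the first aryloxy group turns its enone half into a vinylogous ester, so the second aryloxide adds at the carbon para to it (2,5-pattern), and the doubly donor-substituted quinone resists a third attack by this weak nucleophile.

Step 10
Reactants: 17 2,5-dibromo-3,6-bis(2,3,5-tribromo-4-methoxyphenoxy)-1,4-benzoquinone
Product: 18 2,5-dibromo-3,6-bis(2,3,5-tribromo-4-methoxyphenoxy)benzene-1,4-diol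
Conditions: Na2S2O4 (3 equiv), THF/H2O, rt, N2
Reagents that add atoms: none
Why: Dithionite reduction of the electron-poor quinone to its hydroquinone is fast and neutral, so the aryl bromides, methyl ethers and diaryl ethers are unaffected.

Step 11
Reactants: 18 2,5-dibromo-3,6-bis(2,3,5-tribromo-4-methoxyphenoxy)benzene-1,4-diol
Product: 20 2,5-dibromo-3,6-bis(2,3,5-tribromo-4-hydroxyphenoxy)benzene-1,4-diol (target), via tetrakis(dibromoboryl) ether 19 (not isolated)
Conditions: BBr3 (8 equiv), CH2Cl2, −78 °C → rt; then H2O, 0 °C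
Reagents that add atoms: none
Why: BBr3-mediated aryl methyl ether cleavage (bromide SN2 at the methyl of the boron-complexed ether) is easy for di-ortho-bromoanisoles and leaves diaryl ethers and C–Br bonds intact; no stereocentre is involved.

## Compound list
1 | diethyl succinate | CCOC(=O)CCC(=O)OCC | starting material
2 | triethyl 3-oxopentane-1,2,5-tricarboxylate (racemic, labile) | CCOC(=O)CC(C(=O)OCC)C(=O)CCC(=O)OCC | intermediate (not isolated)
3 | diethyl 2,5-dioxocyclohexane-1,4-dicarboxylate (largely bis-enol; labile centres) | CCOC(=O)C1CC(=O)C(C(=O)OCC)CC1=O | intermediate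
4 | 2,5-dioxocyclohexane-1,4-dicarboxylic acid | OC(=O)C1CC(=O)C(C(=O)O)CC1=O | intermediate (not isolated)
5 | cyclohexane-1,4-dione | O=C1CCC(=O)CC1 | intermediate
6 | 2-bromocyclohexane-1,4-dione (racemic) | O=C1CCC(=O)C(Br)C1 | intermediate (not isolated)
7 | hydroquinone (benzene-1,4-diol) | Oc1ccc(O)cc1 | intermediate (not isolated)
8 | 2,3,5,6-tetrabromobenzene-1,4-diol | Oc1c(Br)c(Br)c(O)c(Br)c1Br | intermediate
9 | 2,3,5,6-tetrabromo-1,4-benzoquinone (bromanil) | O=C1C(Br)=C(Br)C(=O)C(Br)=C1Br | intermediate
10 | 4-hydroxyphenyl benzoate | Oc1ccc(OC(=O)c2ccccc2)cc1 | starting material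
11 | 3,5-dibromo-4-hydroxyphenyl benzoate | Oc1c(Br)cc(OC(=O)c2ccccc2)cc1Br | intermediate
12 | 3,5-dibromo-4-methoxyphenyl benzoate | COc1c(Br)cc(OC(=O)c2ccccc2)cc1Br | intermediate
13 | 3,5-dibromo-4-methoxyphenol | COc1c(Br)cc(O)cc1Br | intermediate
14 | 2,3,5-tribromo-4-methoxyphenol | COc1c(Br)cc(O)c(Br)c1Br | intermediate
15 | sodium 2,3,5-tribromo-4-methoxyphenoxide | COc1c(Br)cc([O-])c(Br)c1Br.[Na+] | intermediate (not isolated)
16 | 2,3,5-tribromo-6-(2,3,5-tribromo-4-methoxyphenoxy)-1,4-benzoquinone | O=C1C(Br)=C(Br)C(=O)C(Oc2cc(Br)c(OC)c(Br)c2Br)=C1Br | intermediate (not isolated)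
17 | 2,5-dibromo-3,6-bis(2,3,5-tribromo-4-methoxyphenoxy)-1,4-benzoquinone | O=C1C(Br)=C(Oc2cc(Br)c(OC)c(Br)c2Br)C(=O)C(Br)=C1Oc3cc(Br)c(OC)c(Br)c3Br | intermediate
18 | 2,5-dibromo-3,6-bis(2,3,5-tribromo-4-methoxyphenoxy)benzene-1,4-diol | Oc1c(Br)c(Oc2cc(Br)c(OC)c(Br)c2Br)c(O)c(Br)c1Oc3cc(Br)c(OC)c(Br)c3Br | intermediate
19 | tetrakis(O-dibromoboryl) ether of 20 | BrB(Br)Oc1c(Br)cc(Oc2c(OB(Br)Br)c(Br)c(Oc3cc(Br)c(OB(Br)Br)c(Br)c3Br)c(OB(Br)Br)c2Br)c(Br)c1Br | intermediate (not isolated)
20 | 2,5-dibromo-3,6-bis(2,3,5-tribromo-4-hydroxyphenoxy)benzene-1,4-diol (CNP0163357.0, achiral) | Oc1c(Br)cc(Oc2c(O)c(Br)c(Oc3cc(Br)c(O)c(Br)c3Br)c(O)c2Br)c(Br)c1Br | target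

## Totals
Total step count: 11.
Longest linear sequence: 7 steps (steps 1–4 then 9–11; the branch of steps 5–8 then 9–11 is equally long).

## Steps most likely to fail

**Step 9 (double aryloxide substitution on bromanil).** The aryloxide is weak and carries an ortho bromine, so the second substitution may stall, or redox and hydrolysis side reactions may intervene. The fallback reverses the polarity of the ether formation, sets out from 9 and does not need 14.
- NaOMe (2 equiv) in MeOH at 0 °C converts 9 into 2,5-dibromo-3,6-dimethoxy-1,4-benzoquinone F6.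
- Na2S2O4 in THF/H2O reduces this to 2,5-dibromo-3,6-dimethoxybenzene-1,4-diol F7.
- SNAr of its bis-phenoxide on commercial 3-bromo-4-fluorobenzaldehyde (K2CO3, DMF, 110 °C, N2) gives 4,4'-[(2,5-dibromo-3,6-dimethoxy-1,4-phenylene)bis(oxy)]bis(3-bromobenzaldehyde) F8.
- Baeyer–Villiger oxidation (mCPBA, CH2Cl2, reflux) gives the corresponding bis(aryl formate) F9.
- Aqueous NaOH/THF followed by HCl hydrolyses this to 1,4-dibromo-2,5-bis(2-bromo-4-hydroxyphenoxy)-3,6-dimethoxybenzene F10.
- Br2 (4.2 equiv) in AcOH fills only the two positions ortho to each outer OH, which is self-limiting. It gives 1,4-dibromo-2,5-dimethoxy-3,6-bis(2,3,5-tribromo-4-hydroxyphenoxy)benzene F11.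
- BBr3 in CH2Cl2 removes the two central methyl groups, and the route is rejoined at the target 20.

**Step 3 (one-pot aromatisation and perbromination of 5).** The risk is a mixture of partly brominated or non-aromatised diones. The fallback sets out from 3 and aromatises before the carboxyl carbons are removed.
- Br2 (1 equiv) in CHCl3 at 0 °C dehydrogenates 3 to diethyl 2,5-dihydroxyterephthalate F1.
- Aqueous NaOH under N2, then HCl, gives 2,5-dihydroxyterephthalic acid F2.
- Excess Br2 in hot aqueous AcOH brominates the two free positions. It also replaces both carboxyl groups (each ortho to an OH) by ipso-bromodecarboxylation, in the manner of salicylic acid to tribromophenol, and oxidises the product.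
- The route is rejoined at 9, bypassing 5 and 8.

**Step 8 (single bromination of 13).** The risk is contamination with the tetrabromophenol, or a sluggish reaction at the buttressed site. The fallback sets out from 13 and replaces electrophilic substitution by a stoichiometric directed metalation.
- ClC(O)NEt2 with K2CO3 in MeCN gives 3,5-dibromo-4-methoxyphenyl N,N-diethylcarbamate F3.
- TMPMgCl·LiCl (1.1 equiv) in THF at −30 °C deprotonates the position between the carbamate and Br. This gives [2,4-dibromo-6-(diethylcarbamoyloxy)-3-methoxyphenyl]magnesium chloride F4.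
- Quenching with BrCl2C–CCl2Br gives 2,3,5-tribromo-4-methoxyphenyl N,N-diethylcarbamate F5.
- NaOH in aqueous EtOH at reflux, then HCl, cleaves the carbamate, and the route is rejoined at 14.

## Further compounds
F1 | step 3 | diethyl 2,5-dihydroxyterephthalate | CCOC(=O)c1cc(O)c(C(=O)OCC)cc1O
F2 | step 3 | 2,5-dihydroxyterephthalic acid | OC(=O)c1cc(O)c(C(=O)O)cc1O
F3 | step 8 | 3,5-dibromo-4-methoxyphenyl N,N-diethylcarbamate | CCN(CC)C(=O)Oc1cc(Br)c(OC)c(Br)c1
F4 | step 8 | [2,4-dibromo-6-(diethylcarbamoyloxy)-3-methoxyphenyl]magnesium chloride | CCN(CC)C(=O)Oc1cc(Br)c(OC)c(Br)c1[Mg]Cl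
F5 | step 8 | 2,3,5-tribromo-4-methoxyphenyl N,N-diethylcarbamate | CCN(CC)C(=O)Oc1cc(Br)c(OC)c(Br)c1Br
F6 | step 9 | 2,5-dibromo-3,6-dimethoxy-1,4-benzoquinone | COC1=C(Br)C(=O)C(OC)=C(Br)C1=O
F7 | step 9 | 2,5-dibromo-3,6-dimethoxybenzene-1,4-diol | COc1c(Br)c(O)c(OC)c(Br)c1O
F8 | step 9 | 4,4'-[(2,5-dibromo-3,6-dimethoxy-1,4-phenylene)bis(oxy)]bis(3-bromobenzaldehyde) | COc1c(Br)c(Oc2ccc(C=O)cc2Br)c(OC)c(Br)c1Oc3ccc(C=O)cc3Br
F9 | step 9 | [(2,5-dibromo-3,6-dimethoxy-1,4-phenylene)bis(oxy)]bis(3-bromo-4,1-phenylene) diformate | COc1c(Br)c(Oc2ccc(OC=O)cc2Br)c(OC)c(Br)c1Oc3ccc(OC=O)cc3Br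
F10 | step 9 | 1,4-dibromo-2,5-bis(2-bromo-4-hydroxyphenoxy)-3,6-dimethoxybenzene | COc1c(Br)c(Oc2ccc(O)cc2Br)c(OC)c(Br)c1Oc3ccc(O)cc3Br
F11 | step 9 | 1,4-dibromo-2,5-dimethoxy-3,6-bis(2,3,5-tribromo-4-hydroxyphenoxy)benzene | COc1c(Br)c(Oc2cc(Br)c(O)c(Br)c2Br)c(OC)c(Br)c1Oc3cc(Br)c(O)c(Br)c3Br
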